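**Retrosynthetic overview**
1. Target 23 ⇐ site-selective acylation of the C4–OH of diene-diol 20 (the C1–OH is neopentylic) ⇐ hydrogenation of the C9=C10 bond of triene-diol 19.
2. 19 ⇐ humulane-type 1,11-closure (C1–C11): the C10=C11 π-bond of a 1,1-dimethylallylborane (from an allene) attacks the C1 aldehyde released from butenolide 15, and boron leaves from C9 where the humulyl cation loses its proton.
3. 15 ⇐ α-hydroxy ketone 13 + Ph3P=C=C=O ⇐ methyl (S)-glycidate 8 (C3–C5, source of the C4 centre) + alkenyl metal from 7.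
4. 7 (6Z olefin plus allene handle) ⇐ propargyl alcohol 1 (anti-carbomagnesiation, iodination, bromide 4) + lithiated 3-methylbuta-1,2-diene 5.
5. Ring order: the temporary five-membered butenolide first (step 6, it locks 2Z), the 11-membered carbocycle last (step 7).

Assumption: humulane numbering is used in the text (C1 = CHOH next to C11 = CMe2; C2=C3 and C6=C7 are the Z olefins; C4 = ester carbon), so the target is (1S,2Z,4S,6Z); systematic names number the ring from the ester carbon; 5, 8 and 21 are bought.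

**Step 1**
Reactants: 1 prop-2-yn-1-ol
Product: 3 (2Z)-3-iodo-2-methylprop-2-en-1-ol, via alkenylmagnesium alkoxide 2 (not isolated)
Conditions: MeMgBr (2.5 equiv), CuI (10 mol%), THF, −10 °C to rt; then I2, −20 °C
Reagents that add atoms: methylmagnesium bromide, C[Mg]Br; iodine, II
Why: CuI-catalysed anti-carbomagnesiation of the propargylic alkoxide (Duboudin–Jousseaume) puts methyl on C7 and magnesium on C6 cis to the CH2O group in a five-membered chelate, and iodinolysis with retention fixes the 6Z geometry (C5 and C8 cis).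

**Step 2**
Reactants: 3 (2Z)-3-iodo-2-methylprop-2-en-1-ol
Product: 4 (1Z)-3-bromo-1-iodo-2-methylprop-1-ene
Conditions: PBr3 (0.4 equiv), Et2O, 0 °C
Reagents that add atoms: phosphorus tribromide, BrP(Br)Br
Why: SN2 bromination of a primary allylic alcohol through its phosphite ester leaves the alkenyl iodide and the olefin geometry untouched.

**Step 3**
Reactants: 4 (1Z)-3-bromo-1-iodo-2-methylprop-1-ene; 5 3-methylbuta-1,2-diene
Product: 7 (1Z)-1-iodo-2,6-dimethylhepta-1,4,5-triene, via allenyllithium 6 (not isolated)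
Conditions: 5 (1.5 equiv), n-BuLi (1.3 equiv), THF, −78 to −50 °C; then 4, −78 to −20 °C
Reagents that add atoms: none
Why: Lithiation of the allenic CH2 terminus and SN2 alkylation of the allylic bromide at the unsubstituted allenyl carbon (the propargylic terminus is tertiary) forms C8–C9 and installs the C9=C10=C11 allene as a latent 1,1-dimethylallyl nucleophile.

**Step 4**
Reactants: 7 (1Z)-1-iodo-2,6-dimethylhepta-1,4,5-triene; 8 methyl (2S)-oxirane-2-carboxylate
Product: 11 methyl (2S,4Z)-2-hydroxy-5,9-dimethyldeca-4,7,8-trienoate, via alkenyllithium 9 (not isolated), via alkenylmagnesium bromide 10 (not isolated)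
Conditions: t-BuLi (2.05 equiv), Et2O, −78 °C; MgBr2·OEt2 (1.1 equiv); CuI (10 mol%), 8 (0.8 equiv), THF, −40 °C
Reagents that add atoms: none
Why: Iodine–lithium exchange with retention followed by CuI-catalysed SN2 opening of the glycidate at its CH2 terminus forms C5–C6, the C4 stereocentre being carried over unchanged from the chiral pool and the 6Z geometry retained.

**Step 5**
Reactants: 11 methyl (2S,4Z)-2-hydroxy-5,9-dimethyldeca-4,7,8-trienoate
Product: 13 (3S,5Z)-3-hydroxy-6,10-dimethylundeca-5,8,9-trien-2-one, via Weinreb amide 12 (not isolated)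
Conditions: MeNH(OMe)·HCl (1.5 equiv), i-PrMgCl (4.5 equiv), THF, −20 °C; then MeMgBr (3 equiv), 0 °C; aq. NH4Cl
Reagents that add atoms: methylmagnesium bromide, C[Mg]Br
Why: In-situ amidation of the ester by the magnesium amide followed by Weinreb ketone synthesis stops at the methyl ketone through the chelated tetrahedral adduct, supplying C3 with its methyl while the alkoxide-bearing C4 centre is not enolised.

**Step 6**
Reactants: 13 (3S,5Z)-3-hydroxy-6,10-dimethylundeca-5,8,9-trien-2-one
Product: 15 (5S)-5-[(2Z)-3,7-dimethylocta-2,5,6-trien-1-yl]-4-methylfuran-2(5H)-one, via phosphorane ester 14 (not isolated)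
Conditions: Ph3P=C=C=O (1.2 equiv), toluene, 80 °C
Reagents that add atoms: (triphenylphosphoranylidene)ketene, O=C=C=P(c1ccccc1)(c1ccccc1)c1ccccc1
Why: Bestmann butenolide synthesis (O-acylation of the carbinol by the ketene ylide, then intramolecular Wittig olefination of the neighbouring ketone) adds C1 and C2, forces C1 and C4 cis across C2=C3 (2Z) by the ring and leaves C4 untouched.

**Step 7**
Reactants: 15 (5S)-5-[(2Z)-3,7-dimethylocta-2,5,6-trien-1-yl]-4-methylfuran-2(5H)-one
Product: 19 (1S,2Z,4S,6E,9Z)-2,5,5,9-tetramethylcycloundeca-2,6,9-triene-1,4-diol, via allylborane 16 (not isolated), via aluminium lactolate 17 (not isolated), via enal aluminium alkoxide 18 (not isolated)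
Conditions: 9-BBN-H (1.05 equiv), THF, 0 °C to rt; dilute to 2 mM with CH2Cl2; i-Bu2AlH (1.05 equiv), −78 °C, then to −20 °C; aq. potassium sodium tartrate (KNaC4H4O6); ethanolamine
Reagents that add atoms: none
Why: Proposed new method: 9-BBN-H hydroborates only the allene (boron to C9, hydrogen to C10) to give a fluxional 1,1-dimethylallylborane; i-Bu2AlH then reduces the butenolide to its aluminium lactolate at −78 °C, and as this opens to the (Z)-enal on warming the C10=C11 π-bond attacks C1 through a closed six-membered allylboration transition state while boron leaves from C9, which is the farnesyl-to-humulyl 1,11-closure with boron in the place of the proton lost from C9 and forms the 11-membered ring; allyldialkylboranes add to aldehydes even at −78 °C, fast enough to outrun furan formation or ene closure onto C6=C7, and no protic group is present before work-up; C1 is set by C4 because the C5 arm of the tether lies on one face of the planar (Z)-enal (C4–H in the olefin plane by allylic 1,3-strain, or O4–Al chelated to the carbonyl), so C11 is delivered to that face to give the like (1S,4S) diol (a 6Z isomer, if formed, converges in step 8); the closest known reactions are reverse prenylation of aldehydes with allene-derived allylboranes, intramolecular allylboration, and one-pot i-Bu2AlH reduction–allylation of lactones.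

**Step 8**
Reactants: 19 (1S,2Z,4S,6E,9Z)-2,5,5,9-tetramethylcycloundeca-2,6,9-triene-1,4-diol
Product: 20 (1S,2Z,4S,9Z)-2,5,5,9-tetramethylcycloundeca-2,9-diene-1,4-diol
Conditions: H2 (3 atm), RhCl(PPh3)3 (5 mol%), benzene–EtOH, rt
Reagents that add atoms: none
Why: Homogeneous hydrogenation with RhCl(PPh3)3 is very sensitive to olefin substitution, so the 1,2-disubstituted C9=C10 bond is saturated while the two trisubstituted Z olefins and both stereocentres are left alone.

**Step 9**
Reactants: 20 (1S,2Z,4S,9Z)-2,5,5,9-tetramethylcycloundeca-2,9-diene-1,4-diol; 21 4-(acetyloxy)benzoyl chloride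
Product: 23 (1S,2Z,4S,9Z)-4-hydroxy-2,5,5,9-tetramethylcycloundeca-2,9-dien-1-yl 4-hydroxybenzoate, via acetate 22 (not isolated)
Conditions: 21 (1.1 equiv), pyridine, DMAP (10 mol%), CH2Cl2, 0 °C; then MeOH, K2CO3 (0.3 equiv), 0 °C
Reagents that add atoms: none
Why: DMAP-catalysed acylation takes the C4 hydroxyl with retention because the C1 hydroxyl is neopentylic next to C11, and the phenolic acetate is then removed by mild base-catalysed methanolysis, which is much faster than cleavage of the alkyl benzoate.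

**Compound list**
1 | prop-2-yn-1-ol | C#CCO | starting material
2 | bromomagnesium (2Z)-3-(bromomagnesio)-2-methylprop-2-en-1-olate (in situ) | Br[Mg]/C=C(C)\CO[Mg]Br | intermediate
3 | (2Z)-3-iodo-2-methylprop-2-en-1-ol | I/C=C(C)\CO | intermediate
4 | (1Z)-3-bromo-1-iodo-2-methylprop-1-ene | I/C=C(C)\CBr | intermediate
5 | 3-methylbuta-1,2-diene | CC(C)=C=C | starting material
6 | (3-methylbuta-1,2-dien-1-yl)lithium (in situ) | [Li]C=C=C(C)C | intermediate
7 | (1Z)-1-iodo-2,6-dimethylhepta-1,4,5-triene | I/C=C(C)\CC=C=C(C)C | intermediate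
8 | methyl (2S)-oxirane-2-carboxylate | COC(=O)[C@@H]1CO1 | starting material
9 | [(1Z)-2,6-dimethylhepta-1,4,5-trien-1-yl]lithium (in situ) | [Li]/C=C(C)\CC=C=C(C)C | intermediate
10 | bromo[(1Z)-2,6-dimethylhepta-1,4,5-trien-1-yl]magnesium (in situ) | Br[Mg]/C=C(C)\CC=C=C(C)C | intermediate
11 | methyl (2S,4Z)-2-hydroxy-5,9-dimethyldeca-4,7,8-trienoate | COC(=O)[C@@H](O)C/C=C(C)\CC=C=C(C)C | intermediate
12 | (2S,4Z)-2-hydroxy-N-methoxy-N,5,9-trimethyldeca-4,7,8-trienamide (in situ, as magnesium alkoxide) | CON(C)C(=O)[C@@H](O)C/C=C(C)\CC=C=C(C)C | intermediate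
13 | (3S,5Z)-3-hydroxy-6,10-dimethylundeca-5,8,9-trien-2-one | CC(=O)[C@@H](O)C/C=C(C)\CC=C=C(C)C | intermediate
14 | (3S,5Z)-6,10-dimethyl-2-oxoundeca-5,8,9-trien-3-yl (triphenyl-λ5-phosphanylidene)acetate (in situ) | CC(=O)[C@@H](OC(=O)C=P(c1ccccc1)(c1ccccc1)c1ccccc1)C/C=C(C)\CC=C=C(C)C | intermediate
15 | (5S)-5-[(2Z)-3,7-dimethylocta-2,5,6-trien-1-yl]-4-methylfuran-2(5H)-one | O=C1C=C(C)[C@H](C/C=C(C)\CC=C=C(C)C)O1 | intermediate
16 | (5S)-5-[(2Z)-5-(9-borabicyclo[3.3.1]nonan-9-yl)-3,7-dimethylocta-2,6-dien-1-yl]-4-methylfuran-2(5H)-one (in situ, boron-bearing carbon fluxional) | O=C1C=C(C)[C@H](C/C=C(C)\CC(B2C3CCCC2CCC3)C=C(C)C)O1 | intermediate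
17 | ({(5S)-5-[(2Z)-5-(9-borabicyclo[3.3.1]nonan-9-yl)-3,7-dimethylocta-2,6-dien-1-yl]-4-methyl-2,5-dihydrofuran-2-yl}oxy)bis(2-methylpropyl)alumane (in situ) | CC(C)C[Al](CC(C)C)OC1C=C(C)[C@H](C/C=C(C)\CC(B2C3CCCC2CCC3)C=C(C)C)O1 | intermediate
18 | (2Z,4S,6Z)-9-(9-borabicyclo[3.3.1]nonan-9-yl)-4-{[bis(2-methylpropyl)alumanyl]oxy}-3,7,11-trimethyldodeca-2,6,10-trienal (in situ) | O=C/C=C(C)\[C@@H](O[Al](CC(C)C)CC(C)C)C/C=C(C)\CC(B1C2CCCC1CCC2)C=C(C)C | intermediate
19 | (1S,2Z,4S,6E,9Z)-2,5,5,9-tetramethylcycloundeca-2,6,9-triene-1,4-diol | C/C1=C/C[C@H](O)/C(C)=C\[C@H](O)C(C)(C)/C=C/C1 | intermediate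
20 | (1S,2Z,4S,9Z)-2,5,5,9-tetramethylcycloundeca-2,9-diene-1,4-diol | C/C1=C/C[C@H](O)/C(C)=C\[C@H](O)C(C)(C)CCC1 | intermediate
21 | 4-(acetyloxy)benzoyl chloride | CC(=O)Oc1ccc(cc1)C(Cl)=O | starting material
22 | (1S,2Z,4S,9Z)-4-hydroxy-2,5,5,9-tetramethylcycloundeca-2,9-dien-1-yl 4-(acetyloxy)benzoate (in situ) | C/C1=C/C[C@H](OC(=O)c2ccc(OC(C)=O)cc2)/C(C)=C\[C@H](O)C(C)(C)CCC1 | intermediate
23 | (1S,2Z,4S,9Z)-4-hydroxy-2,5,5,9-tetramethylcycloundeca-2,9-dien-1-yl 4-hydroxybenzoate | C/C1=C/C[C@H](OC(=O)c2ccc(O)cc2)/C(C)=C\[C@H](O)C(C)(C)CCC1 | target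

**Totals**
Total step count: 9. Longest linear sequence: 9 (5, 8 and 21 are bought).

**Steps most likely to fail**

Step 7 (one-pot hydroboration, lactone semi-reduction and allyl-transfer ring closure; also the step that sets C1). The fallback sets out from 15 and returns at 19. Butenolide 15 alone is reduced with i-Bu2AlH (1.05 equiv, CH2Cl2, −78 °C) and the lactol (5S)-5-[(2Z)-3,7-dimethylocta-2,5,6-trien-1-yl]-4-methyl-2,5-dihydrofuran-2-ol F1 is isolated. The ring is then closed by iridium-catalysed transfer-hydrogenative allene–aldehyde coupling ([Ir(cod)Cl]2, SEGPHOS of the matching hand, 4-cyano-3-nitrobenzoic acid, Cs2CO3, 2-propanol, THF, high dilution, 60 °C). An iridium hydride adds to the allene to give a 1,1-dimethyl-π-allyl that attacks the aldehyde tautomer of F1 through C11, so that the catalyst rather than the substrate controls C1, giving 19.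

Step 8 (chemoselective hydrogenation of the neopentylic C9=C10 bond). The fallback sets out from 19 and returns at 23. The order is reversed: 19 is acylated with 21 as in step 9 to give, through (1S,2Z,4S,6E,9Z)-4-hydroxy-2,5,5,9-tetramethylcycloundeca-2,6,9-trien-1-yl 4-(acetyloxy)benzoate F2, the triene ester (1S,2Z,4S,6E,9Z)-4-hydroxy-2,5,5,9-tetramethylcycloundeca-2,6,9-trien-1-yl 4-hydroxybenzoate F3. Its only disubstituted olefin is then reduced last with diazene F4, generated from 2-nitrobenzenesulfonylhydrazide and Et3N in CH2Cl2 at rt. This is a metal-free concerted syn transfer of H2 whose rate falls steeply with olefin substitution, and it gives 23 directly.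

Step 4 (CuI-catalysed glycidate opening by a hindered alkenyl Grignard that carries an allene). The fallback sets out from 7 and returns at 15, replacing steps 4 to 6. Alkenyllithium 9 (from 7 and t-BuLi) is added to oxirane (BF3·OEt2, −78 °C) to give (3Z)-4,8-dimethylnona-3,6,7-trien-1-ol F5. Buffered Dess–Martin oxidation gives the β,γ-unsaturated aldehyde (3Z)-4,8-dimethylnona-3,6,7-trienal F6, used crude. Methyl (2Z)-3-iodobut-2-enoate F7 (from methyl but-2-ynoate, NaI, AcOH, 110 °C) is coupled with F6 in an enantioselective Nozaki–Hiyama–Kishi reaction (CrCl2, NiCl2 (2 mol%), chiral oxazoline–sulfonamide ligand, Et3N, THF). The resulting methyl (2Z,4S,6Z)-4-hydroxy-3,7,11-trimethyldodeca-2,6,9,10-tetraenoate F8 lactonises in the flask to 15, so that C4 is set by the catalyst instead of the chiral pool.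

**Further compounds**
F1 | step 7 | (5S)-5-[(2Z)-3,7-dimethylocta-2,5,6-trien-1-yl]-4-methyl-2,5-dihydrofuran-2-ol | OC1C=C(C)[C@H](C/C=C(C)\CC=C=C(C)C)O1
F2 | step 8 | (1S,2Z,4S,6E,9Z)-4-hydroxy-2,5,5,9-tetramethylcycloundeca-2,6,9-trien-1-yl 4-(acetyloxy)benzoate | C/C1=C/C[C@H](OC(=O)c2ccc(OC(C)=O)cc2)/C(C)=C\[C@H](O)C(C)(C)/C=C/C1
F3 | step 8 | (1S,2Z,4S,6E,9Z)-4-hydroxy-2,5,5,9-tetramethylcycloundeca-2,6,9-trien-1-yl 4-hydroxybenzoate | C/C1=C/C[C@H](OC(=O)c2ccc(O)cc2)/C(C)=C\[C@H](O)C(C)(C)/C=C/C1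
F4 | step 8 | diazene | N=N
F5 | step 4 | (3Z)-4,8-dimethylnona-3,6,7-trien-1-ol | OCC/C=C(C)\CC=C=C(C)C
F6 | step 4 | (3Z)-4,8-dimethylnona-3,6,7-trienal | O=CC/C=C(C)\CC=C=C(C)C
F7 | step 4 | methyl (2Z)-3-iodobut-2-enoate | COC(=O)/C=C(C)\I
F8 | step 4 | methyl (2Z,4S,6Z)-4-hydroxy-3,7,11-trimethyldodeca-2,6,9,10-tetraenoate | COC(=O)/C=C(C)\[C@@H](O)C/C=C(C)\CC=C=C(C)C
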